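**Assumption:** the target has no stereocentre or other stereo-element (it is achiral), so "single enantiomer" is taken to mean the compound as drawn and no enantiocontrol is needed.

**Retrosynthetic overview**
1. Target 8 ⇐ phenol 6 by late ortho/para dibromination of the free-phenol ring; the other ring is already fully substituted.
2. 6 ⇐ aldehyde 4 by Baeyer–Villiger (Dakin-type) oxidation and formate cleavage, with CHO as a masked OH.
3. 4 ⇐ tetrabromoguaiacol 2 + 2-fluorobenzaldehyde 3 by SNAr, forming the diaryl ether C–O bond.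
4. 2 ⇐ tetrabromocatechol 1 by mono-O-methylation.
5. No ring is formed: both benzene rings are bought, the perbrominated ring first, then the second ring is attached and functionalised.

**Route**

Step 1
Reactants: 1 3,4,5,6-tetrabromobenzene-1,2-diol (tetrabromocatechol)
Product: 2 2,3,4,5-tetrabromo-6-methoxyphenol (tetrabromoguaiacol)
Conditions: MeI (1.05 equiv), KHCO3 (1.0 equiv), DMF, 40 °C; aq. HCl work-up, chromatography
Reagents that add atoms: iodomethane, CI
Why: Williamson mono-O-methylation; with one equivalent of weak base only the more acidic, H-bond-stabilised catechol monoanion is formed and alkylated, so the reaction stops at the guaiacol.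

Step 2
Reactants: 2 2,3,4,5-tetrabromo-6-methoxyphenol; 3 2-fluorobenzaldehyde
Product: 4 2-(2,3,4,5-tetrabromo-6-methoxyphenoxy)benzaldehyde
Conditions: Cs2CO3 (1.5 equiv), 3 (1.5 equiv), DMF, 110 °C
Reagents that add atoms: none
Why: SNAr (addition–elimination) of the caesium phenoxide on the fluoride activated by the ortho-formyl group, metal-free so the four aryl bromides are untouched.

Step 3
Reactants: 4 2-(2,3,4,5-tetrabromo-6-methoxyphenoxy)benzaldehyde
Product: 6 2-(2,3,4,5-tetrabromo-6-methoxyphenoxy)phenol, via aryl formate 5 (not isolated)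
Conditions: mCPBA (1.5 equiv), CH2Cl2, 0 °C to reflux; aq. Na2SO3/NaHCO3 wash; then MeOH, cat. HCl, rt
Reagents that add atoms: 3-chloroperoxybenzoic acid (mCPBA), OOC(=O)c1cccc(Cl)c1
Why: Baeyer–Villiger (Dakin-type) oxidation in which the ortho-aryloxy-substituted aryl group migrates to give the aryl formate, which is cleaved by acid-catalysed methanolysis to the phenol.

Step 4
Reactants: 6 2-(2,3,4,5-tetrabromo-6-methoxyphenoxy)phenol
Product: 8 2,4-dibromo-6-(2,3,4,5-tetrabromo-6-methoxyphenoxy)phenol, via para-monobromide 7 (not isolated)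
Conditions: Br2 (2.1 equiv), AcOH, rt; aq. Na2S2O3 work-up
Reagents that add atoms: bromine, BrBr
Why: Electrophilic aromatic bromination directed by the free OH to its para and then its remaining ortho position, while the fully substituted tetrabromo ring cannot react.

**Compound list**
1 | 3,4,5,6-tetrabromobenzene-1,2-diol (tetrabromocatechol) | Oc1c(O)c(Br)c(Br)c(Br)c1Br | starting material
2 | 2,3,4,5-tetrabromo-6-methoxyphenol | COc1c(O)c(Br)c(Br)c(Br)c1Br | intermediate
3 | 2-fluorobenzaldehyde | O=Cc1ccccc1F | starting material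
4 | 2-(2,3,4,5-tetrabromo-6-methoxyphenoxy)benzaldehyde | COc1c(Br)c(Br)c(Br)c(Br)c1Oc1ccccc1C=O | intermediate
5 | 2-(2,3,4,5-tetrabromo-6-methoxyphenoxy)phenyl formate | COc1c(Br)c(Br)c(Br)c(Br)c1Oc1ccccc1OC=O | intermediate
6 | 2-(2,3,4,5-tetrabromo-6-methoxyphenoxy)phenol | COc1c(Br)c(Br)c(Br)c(Br)c1Oc1ccccc1O | intermediate
7 | 4-bromo-2-(2,3,4,5-tetrabromo-6-methoxyphenoxy)phenol | COc1c(Br)c(Br)c(Br)c(Br)c1Oc1cc(Br)ccc1O | intermediate
8 | 2,4-dibromo-6-(2,3,4,5-tetrabromo-6-methoxyphenoxy)phenol (CNP0266381.0) | COc1c(Br)c(Br)c(Br)c(Br)c1Oc1cc(Br)cc(Br)c1O | target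

**Total step count:** 4
**Longest linear sequence:** 4 steps (1 → 2 → 4 → 6 → 8)

**Steps most likely to fail, with fallbacks**

Step 2 (SNAr with a hindered, weakly nucleophilic tetrabromophenoxide). The fallback sets out from 2 and uses a far more activated electrophile. Compound 2 is heated with 1-fluoro-2-nitrobenzene and K2CO3 in DMF at 90 °C to give 1,2,3,4-tetrabromo-5-methoxy-6-(2-nitrophenoxy)benzene F1. The nitro group is reduced with Fe/NH4Cl in EtOH/H2O at 80 °C, which spares the C–Br bonds, to give 2-(2,3,4,5-tetrabromo-6-methoxyphenoxy)aniline F2. Diazotisation with NaNO2 in aqueous H2SO4/AcOH at 0 °C gives 2-(2,3,4,5-tetrabromo-6-methoxyphenoxy)benzenediazonium hydrogensulfate F3, which is hydroxy-dediazoniated with Cu2O/Cu(NO3)2 in water at rt. This comes back to the route at phenol 6 and bypasses steps 2 and 3.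

Step 3 (hydride instead of aryl migration, giving the benzoic acid rather than the formate). The fallback sets out from 2 and replaces the aldehyde by a methyl ketone, where aryl migration over methyl is reliable. Compound 2 undergoes SNAr with 1-(2-fluorophenyl)ethanone (Cs2CO3, DMF, 110 °C) to give 1-[2-(2,3,4,5-tetrabromo-6-methoxyphenoxy)phenyl]ethan-1-one F4. Baeyer–Villiger oxidation with mCPBA/TFA in CH2Cl2 gives 2-(2,3,4,5-tetrabromo-6-methoxyphenoxy)phenyl acetate F5, and methanolysis (K2CO3, MeOH, rt) comes back to the route at phenol 6.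

Step 1 (mixture of unreacted diol, mono- and dimethyl ether). The fallback sets out from 1 and gives up the selective alkylation. Compound 1 is exhaustively methylated (excess MeI, K2CO3, acetone, reflux) to 1,2,3,4-tetrabromo-5,6-dimethoxybenzene F6. One methyl ether is then removed by nucleophilic demethylation (LiCl, DMF, 140 °C, then aq. HCl), which stops at the mono-phenoxide because the anion deactivates the second ether. This comes back to the route at 2.

**Further compounds**
F1 | step 2 | 1,2,3,4-tetrabromo-5-methoxy-6-(2-nitrophenoxy)benzene | COc1c(Br)c(Br)c(Br)c(Br)c1Oc1ccccc1[N+](=O)[O-]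
F2 | step 2 | 2-(2,3,4,5-tetrabromo-6-methoxyphenoxy)aniline | COc1c(Br)c(Br)c(Br)c(Br)c1Oc1ccccc1N
F3 | step 2 | 2-(2,3,4,5-tetrabromo-6-methoxyphenoxy)benzenediazonium hydrogensulfate | COc1c(Br)c(Br)c(Br)c(Br)c1Oc1ccccc1[N+]#N.OS(=O)(=O)[O-]
F4 | step 3 | 1-[2-(2,3,4,5-tetrabromo-6-methoxyphenoxy)phenyl]ethan-1-one | COc1c(Br)c(Br)c(Br)c(Br)c1Oc1ccccc1C(C)=O
F5 | step 3 | 2-(2,3,4,5-tetrabromo-6-methoxyphenoxy)phenyl acetate | COc1c(Br)c(Br)c(Br)c(Br)c1Oc1ccccc1OC(C)=O
F6 | step 1 | 1,2,3,4-tetrabromo-5,6-dimethoxybenzene | COc1c(OC)c(Br)c(Br)c(Br)c1Br
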